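**Retrosynthetic overview**
1. The only ring, the 1,2-dioxane peroxy-hemiketal, is formed last: a tertiary C6 hydroperoxide adds to the C3 ketone as soon as that ketone exists.
2. C2–C3: the β-keto ester comes from a crossed Claisen condensation of methyl acetate enolate on a γ-hydroperoxy methyl ester, run on the free OOH.
3. C6–OOH: Markovnikov hydroperoxymercuration–demercuration of a 4-methylidene ester; the Z-styrene is left untouched.
4. C5–C6: Negishi coupling of a vinyl triflate with a chiral-pool β-zincio ester, which brings in the C4 methyl centre.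
5. The vinyl triflate comes from a methyl ketone made by copper-catalysed asymmetric conjugate addition of a (Z)-8-phenyloct-7-enyl Grignard reagent (from phenylacetylene and 1,6-dibromohexane) to pent-3-en-2-one, which sets the side-chain methyl centre.

Assumption: the presumed biosynthesis is taken as oxygenation of C6 of an open-chain polyketide β-keto ester to a tertiary hydroperoxide that adds to the C3 ketone; comments use target ring numbering O1, O2, C3 (hemiketal), C4, C5, C6.
Assumption: the ligand enantiomer named in step 3 is taken to give the R ketone; if it gives S, the mirror-image ligand is used.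

**Route**

Step 1
Reactants: 1 phenylacetylene; 2 1,6-dibromohexane (3 equiv)
Product: 4 8-bromo-1-phenyloct-1-yne, via lithium phenylacetylide 3 (not isolated)
Conditions: n-BuLi (1.0 equiv), THF, −78 °C; then 2, DMPU, −78 °C to rt
Reagents that add atoms: none
Why: SN2 alkylation of a lithium acetylide by a primary bromide, with excess dibromide (recovered by distillation) suppressing double alkylation; no stereocentre is formed.

Step 2
Reactants: 4
Product: 5 (Z)-8-bromo-1-phenyloct-1-ene
Conditions: H2 (1 atm), Pd/CaCO3 poisoned with Pb(OAc)2, quinoline, hexane, rt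
Reagents that add atoms: none
Why: Syn semihydrogenation of the aryl alkyne over lead-poisoned palladium (the Lindlar reduction) delivers both hydrogens to one face and fixes the Z olefin, and it is done here because every later step tolerates the styrene whereas the finished peroxide would not tolerate hydrogenation.

Step 3
Reactants: 5; 6 (E)-pent-3-en-2-one
Product: 9 (4R,11Z)-4-methyl-12-phenyldodec-11-en-2-one, via Grignard reagent 7 (not isolated), via magnesium enolate 8 (not isolated)
Conditions: Mg, Et2O, reflux; then 6, CuBr·SMe2 (5 mol%), (S)-1-[(Rp)-2-(diphenylphosphino)ferrocenyl]ethyldicyclohexylphosphine (6 mol%), t-BuOMe, −75 °C, slow addition; 1 M HCl work-up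
Reagents that add atoms: none
Why: Feringa-type copper-catalysed asymmetric conjugate addition of a Grignard reagent to an acyclic enone, in which the chiral ferrocenyl diphosphine–copper complex selects one enantioface of the β-carbon and so sets the side-chain methyl stereocentre as R (about 90% ee expected).

Step 4
Reactants: 9
Product: 11 (4R,11Z)-4-methyl-12-phenyldodeca-1,11-dien-2-yl trifluoromethanesulfonate, via lithium enolate 10 (not isolated)
Conditions: LiN(iPr)2, THF, −78 °C; PhNTf2, −78 to 0 °C; 1 M HCl work-up
Reagents that add atoms: N-phenylbis(trifluoromethanesulfonimide), O=S(=O)(N(c1ccccc1)S(=O)(=O)C(F)(F)F)C(F)(F)F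
Why: Kinetic deprotonation of the methyl ketone at the unhindered CH3 (the other α-position is shielded by the neighbouring methyl-bearing carbon) followed by O-triflation gives the terminal enol triflate, and the existing stereocentre is not touched.

Step 5
Reactants: 11; 12 methyl (S)-3-bromo-2-methylpropanoate
Product: 14 methyl (2R,6R,13Z)-2,6-dimethyl-4-methylidene-14-phenyltetradec-13-enoate, via alkylzinc bromide 13 (not isolated)
Conditions: 12, Zn dust, I2 (5 mol%), DMA, 70 °C; then 11, Pd(PPh3)4 (5 mol%), LiCl, THF, 50 °C
Reagents that add atoms: none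
Why: Negishi sp3–sp2 cross-coupling of the chiral-pool β-zincio ester with the vinyl triflate forms the C5–C6 bond and carries the C4 methyl centre in unchanged, since that centre is α to the ester and untouched by zinc insertion or transmetalation (the descriptor changes from S to R only through the priority rules).

Step 6
Reactants: 14
Product: 16 methyl (2R,4S,6R,13Z)-4-hydroperoxy-2,4,6-trimethyl-14-phenyltetradec-13-enoate, via acetoxymercurio hydroperoxide 15 (not isolated)
Conditions: Hg(OAc)2 (1.1 equiv), anhydrous H2O2 in Et2O (20 equiv), CH2Cl2, 0 °C; then NaBH4, 3 M NaOH, 0 °C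
Reagents that add atoms: hydrogen peroxide, OO
Why: Markovnikov hydroperoxymercuration followed by hydride demercuration (Bloodworth chemistry) is chemoselective for the 1,1-disubstituted olefin because mercuration of an internal Z-olefin is about a hundred times slower, and it creates the tertiary C–OOH centre (C6 of the target) without facial bias, so 16 forms about 1:1 with its 4R epimer and the pair is carried on and separated after ring closure.

Step 7
Reactants: 16; 17 methyl acetate
Product: 20 methyl 2-[(3S,4R,6S)-3-hydroxy-4,6-dimethyl-6-[(2R,9Z)-2-methyl-10-phenyldec-9-en-1-yl]-1,2-dioxan-3-yl]acetate, via lithium ester enolate 18 (not isolated), via hydroperoxy keto ester 19 (not isolated)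
Conditions: 17 (5 equiv), LiN(iPr)2 (4.9 equiv), THF, −78 °C; then 16, −78 to −40 °C; AcOH, −78 °C to rt; SiO2 chromatography
Reagents that add atoms: none
Why: Proposed new method: a crossed Claisen condensation is run on the free hydroperoxide, which is first deprotonated to an unreactive lithium peroxide while the new β-keto ester is held as its C2 enolate so that the C4 methyl centre is not epimerised, and on acidification the 6-hydroperoxy-3-oxo ester closes spontaneously by 6-exo addition of the hydroperoxide to the ketone as in the biosynthesis, the hemiketal carbon settling under thermodynamic control as 3S (axial OH, equatorial CH2CO2Me, equatorial C4 methyl and C6 side chain) while the ring diastereomer from the C6 epimer is removed on silica; the closest known reactions are crossed Claisen condensations of ester enolates on hydroxy esters and the spontaneous hemiketalisation of γ-hydroperoxy ketones.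

**Compound list**
1 | phenylacetylene | C#Cc1ccccc1 | starting material
2 | 1,6-dibromohexane | BrCCCCCCBr | starting material
3 | lithium phenylacetylide | [Li]C#Cc1ccccc1 | intermediate
4 | 8-bromo-1-phenyloct-1-yne | BrCCCCCCC#Cc1ccccc1 | intermediate
5 | (Z)-8-bromo-1-phenyloct-1-ene | BrCCCCCC/C=C\c1ccccc1 | intermediate
6 | (E)-pent-3-en-2-one | C/C=C/C(C)=O | starting material
7 | [(7Z)-8-phenyloct-7-en-1-yl]magnesium bromide | Br[Mg]CCCCCC/C=C\c1ccccc1 | intermediate
8 | bromomagnesium (4R,11Z)-4-methyl-12-phenyldodeca-2,11-dien-2-olate | CC(O[Mg]Br)=C[C@H](C)CCCCCC/C=C\c1ccccc1 | intermediate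
9 | (4R,11Z)-4-methyl-12-phenyldodec-11-en-2-one | CC(=O)C[C@H](C)CCCCCC/C=C\c1ccccc1 | intermediate
10 | lithium (4R,11Z)-4-methyl-12-phenyldodeca-1,11-dien-2-olate | [Li]OC(=C)C[C@H](C)CCCCCC/C=C\c1ccccc1 | intermediate
11 | (4R,11Z)-4-methyl-12-phenyldodeca-1,11-dien-2-yl trifluoromethanesulfonate | C=C(OS(=O)(=O)C(F)(F)F)C[C@H](C)CCCCCC/C=C\c1ccccc1 | intermediate
12 | methyl (S)-3-bromo-2-methylpropanoate | COC(=O)[C@H](C)CBr | starting material
13 | [(2S)-3-methoxy-2-methyl-3-oxopropyl]zinc bromide | COC(=O)[C@H](C)C[Zn]Br | intermediate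
14 | methyl (2R,6R,13Z)-2,6-dimethyl-4-methylidene-14-phenyltetradec-13-enoate | COC(=O)[C@H](C)CC(=C)C[C@H](C)CCCCCC/C=C\c1ccccc1 | intermediate
15 | methyl (2R,6R,13Z)-4-[(acetoxymercurio)methyl]-4-hydroperoxy-2,6-dimethyl-14-phenyltetradec-13-enoate (both C4 epimers) | COC(=O)[C@H](C)CC(C[Hg]OC(C)=O)(OO)C[C@H](C)CCCCCC/C=C\c1ccccc1 | intermediate
16 | methyl (2R,4S,6R,13Z)-4-hydroperoxy-2,4,6-trimethyl-14-phenyltetradec-13-enoate (formed about 1:1 with its 4R epimer) | COC(=O)[C@H](C)C[C@@](C)(OO)C[C@H](C)CCCCCC/C=C\c1ccccc1 | intermediate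
17 | methyl acetate | COC(C)=O | starting material
18 | lithium 1-methoxyethen-1-olate | [Li]OC(=C)OC | intermediate
19 | methyl (4R,6S,8R,15Z)-6-hydroperoxy-4,6,8-trimethyl-3-oxo-16-phenylhexadec-15-enoate | COC(=O)CC(=O)[C@H](C)C[C@@](C)(OO)C[C@H](C)CCCCCC/C=C\c1ccccc1 | intermediate
20 | methyl 2-[(3S,4R,6S)-3-hydroxy-4,6-dimethyl-6-[(2R,9Z)-2-methyl-10-phenyldec-9-en-1-yl]-1,2-dioxan-3-yl]acetate | COC(=O)C[C@]1(O)OO[C@@](C)(C[C@H](C)CCCCCC/C=C\c2ccccc2)C[C@H]1C | target

**Step count and risks**
Total steps: 7. Longest linear sequence: 7 (steps 1 to 7 from phenylacetylene). Stereocentres: the side-chain centre in step 3 (catalyst control), C4 from 12 in step 5, C6 in step 6 (unselective, separated in step 7), C3 in step 7 (thermodynamic).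

Steps most likely to fail:

1. Step 6. The β-peroxyalkyl radical formed during borohydride demercuration can close to an epoxide, the ester may assist lactonisation at the mercurinium stage, and the new centre forms without control, so at best half of the material leads to 20. Fallback (radical instead of ionic oxygenation): starting from 14, cobalt-catalysed hydroperoxysilylation (Co(acac)2 cat., O2, Et3SiH kept limiting because the Z-styrene can also accept a hydrogen atom, EtOH, rt, unreacted 14 recycled) gives methyl (2R,6R,13Z)-2,4,6-trimethyl-14-phenyl-4-[(triethylsilyl)peroxy]tetradec-13-enoate F1; AcOH/THF/H2O removes the silyl group and the route is rejoined at 16.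

2. Step 7. The lithium peroxide may oxidise the ester enolate, the hindered α-branched ester may condense slowly, and C4 could epimerise by proton transfer. Fallback (protected peroxide and a neutral decarboxylative acylation): starting from 16, 2-methoxypropene with pyridinium p-toluenesulfonate gives methyl (2R,4S,6R,13Z)-4-[(2-methoxypropan-2-yl)peroxy]-2,4,6-trimethyl-14-phenyltetradec-13-enoate F2; LiOH in THF/MeOH/H2O gives (2R,4S,6R,13Z)-4-[(2-methoxypropan-2-yl)peroxy]-2,4,6-trimethyl-14-phenyltetradec-13-enoic acid F3; carbonyldiimidazole gives (2R,4S,6R,13Z)-1-(1H-imidazol-1-yl)-4-[(2-methoxypropan-2-yl)peroxy]-2,4,6-trimethyl-14-phenyltetradec-13-en-1-one F4, which is C-acylated by Mg(O2CCH2CO2Me)2 and decarboxylates on work-up to methyl (4R,6S,8R,15Z)-6-[(2-methoxypropan-2-yl)peroxy]-4,6,8-trimethyl-3-oxo-16-phenylhexadec-15-enoate F5; AcOH/THF/H2O cleaves the peroxyketal and the released hydroperoxide closes through 19, rejoining the route at 20.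

3. Step 3. Enantioselectivity on this small β-methyl enone is uncertain, and 1,2-addition competes. Fallback (thioester acceptor, ketone synthesis and olefination instead of enone, triflate and Negishi): starting from 5 (as Grignard reagent 7), addition to S-ethyl (E)-but-2-enethioate F6 (made from (E)-but-2-enoyl chloride, ethanethiol and Et3N) with CuI and the Tol-BINAP enantiomer that gives the 3R product affords S-ethyl (3R,10Z)-3-methyl-11-phenylundec-10-enethioate F7; Fukuyama coupling with zinc reagent 13 (PdCl2(PPh3)2 cat., toluene/THF, rt) gives methyl (2R,6R,13Z)-2,6-dimethyl-4-oxo-14-phenyltetradec-13-enoate F8; Wittig methylenation with Ph3P=CH2 in THF at 0 °C rejoins the route at 14, bypassing steps 3 to 5.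

Further compounds
F1 | step 6 | methyl (2R,6R,13Z)-2,4,6-trimethyl-14-phenyl-4-[(triethylsilyl)peroxy]tetradec-13-enoate (both C4 epimers) | COC(=O)[C@H](C)CC(C)(OO[Si](CC)(CC)CC)C[C@H](C)CCCCCC/C=C\c1ccccc1
F2 | step 7 | methyl (2R,4S,6R,13Z)-4-[(2-methoxypropan-2-yl)peroxy]-2,4,6-trimethyl-14-phenyltetradec-13-enoate | COC(=O)[C@H](C)C[C@@](C)(OOC(C)(C)OC)C[C@H](C)CCCCCC/C=C\c1ccccc1
F3 | step 7 | (2R,4S,6R,13Z)-4-[(2-methoxypropan-2-yl)peroxy]-2,4,6-trimethyl-14-phenyltetradec-13-enoic acid | OC(=O)[C@H](C)C[C@@](C)(OOC(C)(C)OC)C[C@H](C)CCCCCC/C=C\c1ccccc1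
F4 | step 7 | (2R,4S,6R,13Z)-1-(1H-imidazol-1-yl)-4-[(2-methoxypropan-2-yl)peroxy]-2,4,6-trimethyl-14-phenyltetradec-13-en-1-one | O=C(n1ccnc1)[C@H](C)C[C@@](C)(OOC(C)(C)OC)C[C@H](C)CCCCCC/C=C\c1ccccc1
F5 | step 7 | methyl (4R,6S,8R,15Z)-6-[(2-methoxypropan-2-yl)peroxy]-4,6,8-trimethyl-3-oxo-16-phenylhexadec-15-enoate | COC(=O)CC(=O)[C@H](C)C[C@@](C)(OOC(C)(C)OC)C[C@H](C)CCCCCC/C=C\c1ccccc1
F6 | step 3 | S-ethyl (E)-but-2-enethioate | CCSC(=O)/C=C/C
F7 | step 3 | S-ethyl (3R,10Z)-3-methyl-11-phenylundec-10-enethioate | CCSC(=O)C[C@H](C)CCCCCC/C=C\c1ccccc1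
F8 | step 3 | methyl (2R,6R,13Z)-2,6-dimethyl-4-oxo-14-phenyltetradec-13-enoate | COC(=O)[C@H](C)CC(=O)C[C@H](C)CCCCCC/C=C\c1ccccc1
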